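All runs are simulated for substances that don't exist, noise included.

**Small charge.** A small charge of reagent, 0.700 equiv on the substrate, is what I look at first in alder, the flask that is asked about and has been followed up to 2.50 min. Oak differs from it in the second catalyst, 0.4 mol% against 0.2 mol%.

| setting | alder | oak | flask |
|---|---|---|---|
| substrate | 26 mM | 26 mM | 26 mM |
| reagent | 0.70 equiv | 0.70 equiv | 0.700 equiv |
| free catalyst | 0.1 mol% | 0.1 mol% | 0.1 mol% |
| second catalyst | 0.2 mol% | 0.4 mol% | 0.2 mol% |
| remark | the very flask that is asked about, followed so far | run made earlier |  |
| time |  |  | 4.0 min |

- alder (time / min: product / %, substrate / %): 0.167: 9.1, 80.3; 0.333: 26.8, 64.1; 0.667: 47.2, 44.4; 1.00: 60.4, 28.9; 1.33: 64.1, 18.8; 2.00: 68.7, 8.9; 2.50: 69.7, 3.8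
- oak (time / min: product / %, substrate / %): 0.167: 16.1, 81.1; 0.417: 37.0, 60.3; 0.833: 57.9, 36.3; 1.33: 67.8, 16.7; 1.50: 69.5, 15.4; 2.00: 70.1, 10.1; 3.00: 71.4, 1.6

(standard deviation of a reading: 1 percentage point)

- product, in percent of the substrate first charged, at 4.0 min
- what to do for the largest gain in product; "none" if nothing gains more than 2 percentage points (Friday's / Wednesday's / Thursday's / Saturday's / none)
- product present, with what was taken out counted in, in percent of the substrate first charged, after Thursday's
- product present, with what was taken out counted in, in percent of the substrate first charged, after Saturday's

- Friday's: change nothing and wait 8.0 min more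
- Wednesday's: at 4.0 min add reagent, 50.0% of the amount charged, then wait 8.0 min
- Thursday's: at 4.0 min take out 90% of the product then present, then wait 8.0 min
- Saturday's: at 4.0 min add free catalyst, 100% of the amount charged, then wait 8.0 min

- product that was removed still counts
- the numbers in the tables scatter by 1 percentage point (one standard deviation)
- "the catalyst" is free catalyst with its forms; second catalyst is a second catalyst
- additions bring no volume worth counting

**Substrate's clock.** In alder the substrate falls close to a single exponential, so I take its rate constant from one reading: 28.9% left at 1.00 min gives k = 1.24 min⁻¹. Integrating that rate to 4.0 min, substrate left = exp(−k t), gives 0.698%.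

**Stranded share.** So by this reckoning 99.3% of the substrate has been used, but I take reagent as the limiting reagent, one per product, which holds product to 70.0%. That leaves 29.3% in between. This difference, substrate used less reagent charged, is the stranded share.

**My commitment.** I commit to 70.0% of product at 4.0 min. Wednesday's adds reagent worth 35.0% of the substrate charged, more than the stranded share, so I choose it and expect a gain of about 30 percentage points, the stranded share with the substrate left. Friday's, Thursday's and Saturday's bring no reagent, so I leave them at 70.0%.

**Weak link.** The weak link is whether the stranded share exists at all, so I test it on readings that did not set k. At 2.50 min in alder, the reckoning gives 25.5%, while substrate and product fall short of the charge by 26 points. A reading scatters by 1 point, so I keep the link.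

**The forecast.** The forecast gives 70% now, Wednesday's as best, 70% after Thursday's and 70% after Saturday's. Its ground is this: “Product stalls at about 70%, exactly the 0.70 equiv of reagent, so reagent is exhausted.” On these four answers my reckoning and the forecast agree.

**The result.** The flask gives 70.0% at 4.0 min. Wednesday's is best, gaining 30 points, and the product, with what was taken out counted in, stands at 70.0% after Thursday's and at 70.0% after Saturday's. At 4.00 min the reagent left is 0%.

    substrate + free catalyst → free catalyst + intermediate (k = 792 M⁻¹ s⁻¹)
    reagent + second catalyst + intermediate → second catalyst + product (k = 3.15 × 10⁵ M⁻² s⁻¹)

In the flask, the stranded share of 29.3% stands beside 29.3% of intermediate at 4.00 min.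

**Second flask.** For a neighbour flask charged with 0.280 equiv of reagent, the same subtraction at 4.0 min gives a stranded share of 71.3% and product of 28.0%. Computed, it holds 71.3% of intermediate and 28.0% of product.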